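**Assumption:** the target SMILES has no stereocentres and no stereogenic double bond (the C3=C4 alkene is endocyclic, the prenyl alkene carries two methyls), so the compound is achiral and there is no enantiomer to control. The route has not been run; yields and selectivities are expectations from analogous chemistry.

## Retrosynthetic overview

1. The target is released by global desilylation of its tris-TIPS ether; the 2H-pyran ring is closed last by intramolecular Mitsunobu etherification of a (Z)-o-hydroxycinnamyl alcohol.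
2. That diol comes from DIBAL 1,2-reduction of a 3-arylcoumarin, which fixes the Z geometry needed for ring closure.
3. The 5-OMe/6-prenyl pattern comes from a 5-O-allyl coumarin: Claisen shift to C6 (C4a is blocked), O-methylation of the liberated 5-OH, then cross-metathesis of allyl to prenyl.
4. The coumarin comes from a salicylaldehyde and 2,4-bis(silyloxy)phenylacetic acid (O-acylation, then intramolecular Knoevenagel). The three oxygens of 2,4,6-trihydroxybenzaldehyde are differentiated by silylating the 4-OH and allylating one of the two equivalent ortho-OH groups.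
5. Ring order: A and B rings are bought; the lactone ring is formed first, opened reductively, and re-closed as the 2H-chromene.

## Route

**Step 1**
Reactants: **1** 2,4,6-trihydroxybenzaldehyde; **2** triisopropylsilyl chloride (TIPSCl)
Product: **3** 2,6-dihydroxy-4-(triisopropylsilyloxy)benzaldehyde
Conditions: TIPSCl (1.05 eq), imidazole, DMF, 0 °C
Reagents that add atoms: TIPSCl, CC(C)[Si](Cl)(C(C)C)C(C)C
Why: Selective O-silylation; the para OH is the most acidic and the only one not hydrogen-bonded to the aldehyde, so it reacts first.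

**Step 2**
Reactants: **3**; **4** allyl alcohol
Product: **5** 2-(allyloxy)-6-hydroxy-4-(triisopropylsilyloxy)benzaldehyde
Conditions: allyl alcohol (1.1 eq), PPh3, DIAD, THF, 0 °C to rt
Reagents that add atoms: allyl alcohol, C=CCO
Why: Mitsunobu etherification under neutral conditions (silyl ether safe); the two ortho-OH groups are equivalent, and the remaining one becomes more strongly chelated, which slows a second alkylation.

**Step 3**
Reactants: **6** 2,4-dihydroxyphenylacetic acid; **2** TIPSCl
Product: **7** 2-[2,4-bis(triisopropylsilyloxy)phenyl]acetic acid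
Conditions: TIPSCl (3.3 eq), imidazole, DMF, rt; then K2CO3, MeOH/THF/H2O, 0 °C (cleaves the silyl ester only)
Reagents that add atoms: TIPSCl, CC(C)[Si](Cl)(C(C)C)C(C)C
Why: Exhaustive silylation followed by selective hydrolysis of the much more labile silyl ester leaves the two aryl TIPS ethers.

**Step 4**
Reactants: **5**; **7**
Product: **8** 5-(allyloxy)-3-[2,4-bis(triisopropylsilyloxy)phenyl]-7-(triisopropylsilyloxy)-2H-chromen-2-one
Conditions: EDC·HCl, DMAP, CH2Cl2, rt; then DBU, rt to 40 °C (one pot)
Reagents that add atoms: none (both partners are the listed reactants; 2 H2O lost)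
Why: Steglich esterification of the single free phenol, then intramolecular Knoevenagel condensation of the aryl arylacetate onto the ortho aldehyde (a mild Perkin-type coumarin synthesis) forms the lactone ring.

**Step 5**
Reactants: **8**
Product: **9** 6-allyl-5-hydroxy-3-[2,4-bis(triisopropylsilyloxy)phenyl]-7-(triisopropylsilyloxy)-2H-chromen-2-one
Conditions: PhNEt2, 190 °C (sealed tube or microwave), Ar
Reagents that add atoms: none
Why: Aromatic Claisen rearrangement; of the two positions ortho to O5, C4a is a ring-fusion carbon, so the allyl group goes to C6 and the phenol re-forms.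

**Step 6**
Reactants: **9**; **10** trimethylsilyldiazomethane
Product: **11** 6-allyl-5-methoxy-3-[2,4-bis(triisopropylsilyloxy)phenyl]-7-(triisopropylsilyloxy)-2H-chromen-2-one
Conditions: TMSCHN2 (2 M in hexanes), i-Pr2NEt, MeCN/MeOH 9:1, rt
Reagents that add atoms: TMSCHN2, C[Si](C)(C)C=[N+]=[N-] (supplies the O-methyl carbon)
Why: Base-free O-methylation of the only free phenol; avoiding carbonate/MeI protects the activated 7-O-silyl ether from cleavage and mis-methylation.

**Step 7**
Reactants: **11**; **12** 2-methyl-2-butene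
Product: **13** 5-methoxy-6-(3-methylbut-2-en-1-yl)-3-[2,4-bis(triisopropylsilyloxy)phenyl]-7-(triisopropylsilyloxy)-2H-chromen-2-one
Conditions: Grubbs II (5 mol %), 2-methyl-2-butene/CH2Cl2, 40 °C
Reagents that add atoms: 2-methyl-2-butene, CC=C(C)C
Why: Olefin cross-metathesis converts the terminal allyl group into prenyl; the trisubstituted, conjugated coumarin alkene does not react.

**Step 8**
Reactants: **13**
Product: **14** (Z)-2-[2,4-bis(triisopropylsilyloxy)phenyl]-3-[2-hydroxy-6-methoxy-5-(3-methylbut-2-en-1-yl)-4-(triisopropylsilyloxy)phenyl]prop-2-en-1-ol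
Conditions: DIBAL-H (4.5 eq), CH2Cl2, −78 to 0 °C; Rochelle salt work-up; use crude
Reagents that add atoms: none
Why: 1,2-Reduction of the lactone (through the lactol/aldehyde) gives the allylic alcohol and frees the ring phenol; the alkene geometry (CH2OH cis to the A ring) is inherited from the coumarin.

**Step 9**
Reactants: **14**
Product: **15** 5-methoxy-6-(3-methylbut-2-en-1-yl)-7-(triisopropylsilyloxy)-3-[2,4-bis(triisopropylsilyloxy)phenyl]-2H-chromene
Conditions: PPh3, DIAD, THF (0.02 M), 0 °C to rt
Reagents that add atoms: none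
Why: Intramolecular Mitsunobu etherification; the only free phenol is held cis to the activated primary allylic alcohol, so 6-membered closure to the 2H-chromene is the only cyclisation available (the B-ring 2'-O is silylated, so no benzofuran forms).

**Step 10**
Reactants: **15**
Product: **16** dehydroglyasperin C, 4-[7-hydroxy-5-methoxy-6-(3-methylbut-2-en-1-yl)-2H-chromen-3-yl]benzene-1,3-diol
Conditions: TBAF (3.5 eq)/AcOH (3.5 eq), THF, 0 °C, Ar, dark; degassed work-up
Reagents that add atoms: none
Why: Fluoride desilylation of the three aryl TIPS ethers under buffered, non-acidic conditions avoids acid-promoted cyclisation onto the prenyl group or the electron-rich C3=C4 alkene.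

## Compound list

1 | 2,4,6-trihydroxybenzaldehyde | O=Cc1c(O)cc(O)cc1O | starting material
2 | triisopropylsilyl chloride | CC(C)[Si](Cl)(C(C)C)C(C)C | starting material (reagent)
3 | 2,6-dihydroxy-4-(triisopropylsilyloxy)benzaldehyde | O=Cc1c(O)cc(O[Si](C(C)C)(C(C)C)C(C)C)cc1O | intermediate
4 | allyl alcohol | C=CCO | starting material (reagent)
5 | 2-(allyloxy)-6-hydroxy-4-(triisopropylsilyloxy)benzaldehyde | C=CCOc1cc(O[Si](C(C)C)(C(C)C)C(C)C)cc(O)c1C=O | intermediate
6 | 2,4-dihydroxyphenylacetic acid | OC(=O)Cc1ccc(O)cc1O | starting material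
7 | 2-[2,4-bis(triisopropylsilyloxy)phenyl]acetic acid | OC(=O)Cc1ccc(O[Si](C(C)C)(C(C)C)C(C)C)cc1O[Si](C(C)C)(C(C)C)C(C)C | intermediate
8 | 5-(allyloxy)-3-[2,4-bis(TIPSO)phenyl]-7-(TIPSO)-2H-chromen-2-one | C=CCOc1cc(O[Si](C(C)C)(C(C)C)C(C)C)cc2OC(=O)C(=Cc12)c1ccc(O[Si](C(C)C)(C(C)C)C(C)C)cc1O[Si](C(C)C)(C(C)C)C(C)C | intermediate
9 | 6-allyl-5-hydroxy-3-[2,4-bis(TIPSO)phenyl]-7-(TIPSO)-2H-chromen-2-one | C=CCc1c(O[Si](C(C)C)(C(C)C)C(C)C)cc2OC(=O)C(=Cc2c1O)c1ccc(O[Si](C(C)C)(C(C)C)C(C)C)cc1O[Si](C(C)C)(C(C)C)C(C)C | intermediate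
10 | trimethylsilyldiazomethane | C[Si](C)(C)C=[N+]=[N-] | starting material (reagent)
11 | 6-allyl-5-methoxy-3-[2,4-bis(TIPSO)phenyl]-7-(TIPSO)-2H-chromen-2-one | C=CCc1c(O[Si](C(C)C)(C(C)C)C(C)C)cc2OC(=O)C(=Cc2c1OC)c1ccc(O[Si](C(C)C)(C(C)C)C(C)C)cc1O[Si](C(C)C)(C(C)C)C(C)C | intermediate
12 | 2-methyl-2-butene | CC=C(C)C | starting material (reagent)
13 | 5-methoxy-6-prenyl-3-[2,4-bis(TIPSO)phenyl]-7-(TIPSO)-2H-chromen-2-one | CC(C)=CCc1c(O[Si](C(C)C)(C(C)C)C(C)C)cc2OC(=O)C(=Cc2c1OC)c1ccc(O[Si](C(C)C)(C(C)C)C(C)C)cc1O[Si](C(C)C)(C(C)C)C(C)C | intermediate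
14 | (Z)-2-[2,4-bis(TIPSO)phenyl]-3-[2-hydroxy-6-methoxy-5-prenyl-4-(TIPSO)phenyl]prop-2-en-1-ol | OC/C(c1ccc(O[Si](C(C)C)(C(C)C)C(C)C)cc1O[Si](C(C)C)(C(C)C)C(C)C)=C\c1c(O)cc(O[Si](C(C)C)(C(C)C)C(C)C)c(CC=C(C)C)c1OC | intermediate
15 | 5-methoxy-6-prenyl-7-(TIPSO)-3-[2,4-bis(TIPSO)phenyl]-2H-chromene | COc1c2c(cc(O[Si](C(C)C)(C(C)C)C(C)C)c1CC=C(C)C)OCC(c1ccc(O[Si](C(C)C)(C(C)C)C(C)C)cc1O[Si](C(C)C)(C(C)C)C(C)C)=C2 | intermediate
16 | dehydroglyasperin C | COc1c2c(cc(O)c1CC=C(C)C)OCC(c1ccc(O)cc1O)=C2 | target

(TIPSO = triisopropylsilyloxy; prenyl = 3-methylbut-2-en-1-yl.)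

## Summary

**Total steps:** 10
**Longest linear sequence:** 9 (steps 1, 2, 4, 5, 6, 7, 8, 9, 10; step 3 is the one-step side branch)

**Three steps most likely to fail, with fallbacks**

1. **Step 5, Claisen on the tris-silyl coumarin** (190 °C; possible para migration to C8 or silyl loss). Fallback: use a reverse-prenyl ether in place of the allyl ether and the metathesis. Couple **3** with **7** to the 5-hydroxycoumarin, alkylate with 3-chloro-3-methylbut-1-yne (CuCl2 cat., DBU), and semi-hydrogenate (Lindlar). The resulting 1,1-dimethylallyl ether rearranges at about 100–120 °C directly to the 6-prenyl-5-hydroxycoumarin; methylation then gives **13**.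

2. **Step 4, coumarin annulation** (electron-rich aldehyde, hindered acid, base-sensitive silyl ethers). Fallback: form the C3–aryl bond by cross-coupling. Treat **5** with Ph3P=C(Br)CO2Et (Wittig/lactonisation) to get the 3-bromocoumarin, then Suzuki–Miyaura couple with 2,4-bis(TIPSO)phenylboronic acid pinacol ester to reach **8**.

3. **Step 1, selective mono-silylation** (and survival of the activated 4-O-silyl ether through steps 2–6). Fallback: differentiate the oxygens with MOM groups and do the Claisen on the aldehyde. The sequence is **1** to 2-hydroxy-4,6-bis(MOMO)benzaldehyde, O-allylation, Claisen (C3 is the only open ortho site), O-methylation, MOM removal with HCl/MeOH (before any prenyl or chromene is present), cross-metathesis, and selective 4-O-silylation. The resulting 2-hydroxy-6-methoxy-5-prenyl-4-(TIPSO)benzaldehyde is then coupled with **7** under step 4 conditions to give **13** directly (about two steps longer).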